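(The constants used here stand for no real mixture; the flask was simulated.)

In a one-step world where substrate simply turned into target, every charge would keep the same fraction left; step two alone would leave 99.2% after 25 min. This flask has more to it: target speeds its own making, and solid can take it out of solution.

the same everywhere: time 25 min

| flask | substrate |
|---|---|
| delta | 0.050 M |
| beta | 0.10 M |
| gamma | 0.20 M |
| theta | 0.40 M |

    substrate + target → 2 target (k1 = 0.0563 M⁻¹ s⁻¹)
    substrate → target (k2 = 5.36 × 10⁻⁶ s⁻¹)
    target → over-reaction product (k3 = 2.78 × 10⁻⁵ s⁻¹)
    crystals ⇌ target, rate k4*(cs4 - [target]) while solid is left; crystals form when [target] > cs4 (cs4 = 43 mM, k4 = 0.00875 s⁻¹)

- amounts and yields of target count crystals too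
- given per volume of solution although it is solid: crystals
- the concentration of target that is asked is that of its free form alone
- "hardly changes" means that all values lie within two and a half points (for a concentration: within two and a half percent of the largest)
- run time (delta): 25 min

* [target] (only what is free in solution) at the end for delta, beta, gamma, theta, in this order
* how the row runs (falls all the way / hardly changes / rises, then falls / rises all the way / falls, then rises)

My reckoning works with the fraction of substrate left through R, the ratio of made to left. Before any solid appears, R starts at zero, and R plus a small constant s grows exponentially at a pace k, which is step one's constant times the charge plus step two's constant, 0.169 min⁻¹ in delta; s is step two's constant over k, 0.00190 in delta. I drop step three, since the half-life of target by that step, 6.9 h, is longer than the run. In delta, R reaches 0.129, which gives 0.00570 M target. The same growth puts the passing of the solubility in delta at 47.8 min, later than the end, so delta stays free of crystals. In beta it comes at 19.7 min, and in theta at 4.61 min.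

Two chemists now part. The first holds that free target, once past the solubility, sits on it, so beta, gamma and theta each read 0.043 M. The second says crystals need time, and sets the making of target by step one equal to its clearing by crystals, a steady state. Call Ac the substrate concentration at which step one's constant times substrate equals the crystal constant, 0.155 M. Free target then stands at the solubility times Ac/(Ac − substrate).

I side with the second for beta: crystals respond within 1.90 min, shorter than the 5.25 min remaining. With free target near solubility, substrate falls pseudo-first-order with lifetime 6.88 min, from 0.0570 M to 0.0266 M, which gives 0.0519 M free target. In theta, substrate at passing, 0.357 M, exceeds Ac, so the steady state cannot hold at first. The same lifetime still gives a rough figure for the end in theta, 0.0185 M of substrate, which is below Ac, and the rule then gives 0.0488 M free target, less than my beta. With delta, beta and theta so placed, I expect the row to run: rises, then falls.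

The forecast takes the second side: 0.0056 M, 0.052 M, 0.0455 M, 0.0436 M, so rises, then falls, with beta one that “still sits in a supersaturated overshoot”. Its delta lies slightly below mine.

The flasks give 0.00553 M, 0.0527 M, 0.0458 M and 0.0437 M, and the row runs: rises, then falls. In beta, 23% of the substrate is left at the end, and crystals hold 23.5% of the charge. Put into the Ac rule, that substrate gives 0.0505 M free target against the 0.0527 M found. The first chemist's region is theta, where the substrate left, 0.00191 M, lies far below Ac, and the rule gives 0.0435 M, with 0.0437 M found beside a solubility of 0.043 M.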